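Core atoms carry longipinane numbers: C1 ketone, C2=C3 (C15 is the methyl on C3), C4 and C11 bridgeheads, C5 the cyclobutane CH bonded to C6 (CMe2), C7 epoxy-ester carbinol, C8, C9 angelate carbinol, C10 quaternary methyl-bearing carbon. Ring A is C1–C2–C3–C4–C10–C11, ring B the cyclobutane C4–C5–C11–C10, ring C the seven-membered ring C5–C6–C7–C8–C9–C10–C11.
Retrosynthetic cuts, in order: the ester C–O bonds at C9 and C7; C5–C6 (aldol of the CMe2 carbon onto a cyclobutanone, the C5 oxygen being removed afterwards); C5–C11 and C4–C10 (intramolecular vinylketene–alkene [2+2]); C1–C2 (vinylogous Mukaiyama aldol); C8–C9 (boron aldol).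
Enabling feature: ring B is the four-membered ring of a bicyclo[3.1.1]heptenone bridged by ring A across C4 and C11, and C5 bears only hydrogen and C6. C5 can therefore enter as a ketene carbon, become the cyclobutanone carbonyl, and then be the electrophile on which ring C closes.
Forward order: two aldol reactions assemble an acyclic C15 trienoic acid; rings A and B form together in the [2+2]; ring C closes by aldol addition; C5 is deoxygenated, the esters are attached and the ring A enone is revealed last.
Stereochemistry: C9 from the Ipc2BCl aldol; a temporary C1 carbinol from the catalytic vinylogous aldol, which with the E alkene sets C4, C10 and C11; C5 by ring constraint; C7 by hydroxyl-directed Evans–Tishchenko reduction; the epoxide by Sharpless epoxidation of tiglyl alcohol; the Z alkene from angelic acid.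

Key step: step 9

Remark 1: the geometry of the ketene acetal double bond of 10 is immaterial and is left undefined.
Remark 2: step 9 may also give some ring-alkene (C2=C3) isomer of 16; carried through the same operations it would give enone 31 directly at step 20, so both isomers converge.
Remark 3: the reagent antipodes named in steps 1, 6 and 13 are those expected from the usual models and should be confirmed on the first adducts (Mosher esters).

Step 1
Reactants: 1 (E)-4-acetoxy-2-methylbut-2-enal; 2 3-methylbutan-2-one
Product: 4 (5R,6E)-8-acetoxy-5-hydroxy-2,6-dimethyloct-6-en-3-one, via enol borinate 3 (not isolated)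
Conditions: (−)-Ipc2BCl, Et3N, Et2O, 0 °C; then 1, −78 → −20 °C; H2O2, pH 7 buffer, MeOH
Reagents that add atoms: none
Why: Ipc2BCl/Et3N enolises the methyl ketone on its methyl side and the enol borinate adds to the enal in a reagent-controlled boron aldol; the (−)-reagent (from (+)-α-pinene) is expected to attack the re face and give (R)-C9, enantioselectivity is only moderate for methyl ketones, and the minor enantiomer is removed as a diastereomer after step 6.

Step 2
Reactants: 4 aldol adduct
Product: 5 triethylsilyl ether of 4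
Conditions: Et3SiCl, imidazole, DMF, 0 °C
Reagents that add atoms: chlorotriethylsilane, CC[Si](Cl)(CC)CC
Why: Standard silylation of a secondary alcohol masks the β-hydroxy ketone against retro-aldol and oxidation without touching C9.

Step 3
Reactants: 5 silyl ether acetate
Product: 6 primary allylic alcohol
Conditions: K2CO3 (0.2 equiv), MeOH, 0 °C, short reaction time
Reagents that add atoms: none
Why: Base-catalysed transesterification of the unhindered primary allylic acetate is fast at 0 °C, so brief exposure should spare the triethylsilyl ether and the β-silyloxy ketone.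

Step 4
Reactants: 6 allylic alcohol
Product: 7 (2E,4R)-3,7-dimethyl-6-oxo-4-(triethylsilyloxy)oct-2-enal
Conditions: MnO2, CH2Cl2, rt
Reagents that add atoms: none
Why: MnO2 oxidation of an allylic alcohol is neutral, stops at the aldehyde and keeps the E geometry.

Step 5
Reactants: 8 methyl 3-methylbut-2-enoate
Product: 10 silyl dienol ether of 8, via lithium dienolate 9 (not isolated)
Conditions: LiN(iPr)2 (LDA), THF, −78 °C; tBuMe2SiCl, DMPU, −78 °C → rt
Reagents that add atoms: tert-butylchlorodimethylsilane, CC(C)(C)[Si](C)(C)Cl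
Why: γ-Deprotonation of the enoate and O-silylation of the extended enolate is the standard route to a vinylogous silyl ketene acetal.

Step 6
Reactants: 7 enal; 10 silyl dienol ether
Product: 11 methyl (2E,5S,6E,8R)-5-hydroxy-3,7,11-trimethyl-10-oxo-8-(triethylsilyloxy)dodeca-2,6-dienoate
Conditions: SiCl4 (1.1 equiv), (S,S)-binaphthyldiamine-derived bisphosphoramide (5 mol%), iPr2NEt (cat.), CH2Cl2, −78 °C; aq. NaHCO3
Reagents that add atoms: none
Why: In this Lewis-base-activated SiCl4 vinylogous Mukaiyama aldol the chiral chlorosilyl cation binds only the aldehyde (the ketone is inert), the dienol ether reacts at its γ-carbon, and the catalyst antipode (S,S expected, si-face attack) sets the temporary (S)-C1 carbinol independently of the remote C9 centre.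

Step 7
Reactants: 11 hydroxy enoate
Product: 12 tert-butyldimethylsilyl ether of 11
Conditions: tBuMe2SiCl, imidazole, DMF, rt
Reagents that add atoms: tert-butylchlorodimethylsilane, CC(C)(C)[Si](C)(C)Cl
Why: Silylation of the secondary allylic alcohol under mild base gives a C1 protecting group that outlasts the triethylsilyl ether at C9 and does not enolise the ketone.

Step 8
Reactants: 12 methyl ester
Product: 13 trienoic acid
Conditions: Me3SnOH, ClCH2CH2Cl, 80 °C; 0.05 M HCl wash
Reagents that add atoms: trimethyltin hydroxide, C[Sn](C)(C)O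
Why: Me3SnOH hydrolyses methyl esters under nearly neutral conditions, avoiding the elimination of the β-silyloxy ketone and the silyl loss that aqueous hydroxide would risk.

Step 9
Reactants: 13 trienoic acid
Product: 16 bicyclo[3.1.1]heptan-6-one, via acid chloride 14 (not isolated), via vinylketene 15 (not isolated)
Conditions: 1-chloro-N,N,2-trimethylprop-1-en-1-amine, CH2Cl2, 0 °C → rt; then syringe-pump addition to Et3N, toluene, 110 °C (final 0.005 M)
Reagents that add atoms: none
Why: Et3N removes a γ-proton from the methyl group cis to the acyl chloride to give vinylketene 15, whose electrophilic carbonyl carbon (future C5) attacks the alkene CH (C11) while the developing tertiary cation at C10 is captured by the ketene α-carbon (C4), an asynchronous thermal [2+2] that is suprafacial on the alkene. The closest known reaction type is the intramolecular cycloaddition of vinylketenes from 3-methylalk-2-enoyl chlorides with a trisubstituted alkene three atoms away, which gives 2-methylidenebicyclo[3.1.1]heptan-6-ones. The C5–C11 bond closes a six-membered ring in the exo mode and the C4–C10 bond then closes the cyclobutanone in the crossed sense, which at the same time completes ring A as the second six-membered ring of a bicyclo[3.1.1]heptane and not a bicyclo[3.2.0] system. The E alkene puts the C10 methyl syn to the three-carbon bridge and the side chain on the face next to the cyclobutanone, the short tether forces the C4 and C11 hydrogens cis, and the absolute sense at C4, C10 and C11 comes from the C1 silyloxy stereocentre. The selectivity needed is facial: with the tether on the attacked face, the C1–H bond should point to the rear face toward which the C10 methyl swings as C10 pyramidalises and the silyloxy group should lie outside in the alkene plane, so the silyl ether ends up syn to the carbonyl bridge and anti to the crowded C10 bridge. Regiochemistry follows from the alkene substitution (tertiary versus secondary cationic character), and high dilution suppresses ketene dimerisation.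

Step 10
Reactants: 16 bicyclic cyclobutanone
Product: 17 hydroxy ketone (C9–OH free)
Conditions: AcOH/THF/H2O (3:1:1), rt
Reagents that add atoms: none
Why: Mild aqueous acid cleaves a triethylsilyl ether much faster than the secondary tert-butyldimethylsilyl ether, and the non-enolisable cyclobutanone only hydrates reversibly.

Step 11
Reactants: 17 hydroxy ketone
Product: 19 tricyclic keto diol with tertiary cyclobutanol, via dilithium enolate 18 (not isolated)
Conditions: LiN(iPr)2 (LDA, 2.5 equiv), THF, −78 → −20 °C; aq. NH4Cl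
Reagents that add atoms: none
Why: In this aldolate-dianion aldol the C9 lithium alkoxide steers the second deprotonation to the α' (isopropyl) carbon and blocks β-elimination, and the tetrasubstituted enolate adds to the strained cyclobutanone from its lower face to close the seven-membered ring; the methylene enolate has no unstrained cyclisation mode, and the ring constraint fixes C5 with C6 cis to the C9-bearing chain on ring B.

Step 12
Reactants: 20 tiglic acid
Product: 21 (E)-2-methylbut-2-en-1-ol
Conditions: LiAlH4, Et2O, 0 °C → rt; Na2SO4·10H2O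
Reagents that add atoms: none
Why: LiAlH4 reduces the conjugated acid to the allylic alcohol in a 1,2 sense without touching the trisubstituted alkene.

Step 13
Reactants: 21 tiglyl alcohol
Product: 22 [(2R,3R)-2,3-dimethyloxiran-2-yl]methanol
Conditions: Ti(OiPr)4 (10 mol%), D-(−)-diethyl tartrate (12 mol%), tBuOOH, 4 Å MS, CH2Cl2, −20 °C
Reagents that add atoms: tert-butyl hydroperoxide, CC(C)(C)OO
Why: Sharpless asymmetric epoxidation of an E-trisubstituted allylic alcohol is stereospecific (methyls stay cis) and the D-(−)-tartrate is expected to deliver oxygen to the face that gives the (2R,3R)-epoxy alcohol.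

Step 14
Reactants: 22 epoxy alcohol
Product: 23 (2S,3R)-2,3-dimethyloxirane-2-carboxylic acid
Conditions: RuCl3·xH2O (2 mol%), NaIO4, CCl4/MeCN/H2O, rt
Reagents that add atoms: water, O
Why: RuO4 generated in situ oxidises the primary alcohol through the aldehyde hydrate to the acid without opening the epoxide or touching either stereocentre (the C2 descriptor changes only because the CIP priorities change).

Step 15
Reactants: 19 tricyclic keto diol
Product: 24 C9 monoacetate of the 7,9-anti diol
Conditions: SmI2 (0.3 equiv), MeCHO (10 equiv), THF, −10 °C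
Reagents that add atoms: acetaldehyde, CC=O
Why: In the Evans–Tishchenko reduction the C9 hydroxyl forms a samarium-bound hemiacetal with acetaldehyde and delivers its hydride to the C7 ketone on its own face, giving the trans (anti) 7,9-diol with (R)-C7 and leaving C9 as the acetate and C7–OH free; the hindered tertiary C5–OH would direct to the same face.

Step 16
Reactants: 24 monoacetate diol; 23 epoxy acid
Product: 26 C7 epoxy ester with free tertiary C5–OH, via mixed anhydride 25 (not isolated)
Conditions: 23, 2,4,6-trichlorobenzoyl chloride, Et3N, THF, rt; then 24, DMAP (0.5 equiv), toluene, rt → 40 °C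
Reagents that add atoms: none
Why: Yamaguchi esterification through the acylpyridinium ion acylates the hindered secondary C7 alcohol with retention at all centres, while the tertiary cyclobutanol is inert; the temperature is kept low to limit 1,3-acetyl migration.

Step 17
Reactants: 26 tertiary cyclobutanol
Product: 27 C5 methyl oxalate
Conditions: ClC(O)CO2Me, DMAP (cat.), pyridine, CH2Cl2, 0 °C → rt
Reagents that add atoms: methyl chlorooxoacetate, COC(=O)C(Cl)=O
Why: DMAP-catalysed acylation with the small, highly electrophilic oxalyl monoester chloride is the usual way to activate a tertiary alcohol for radical deoxygenation, and no other free hydroxyl is present.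

Step 18
Reactants: 27 methyl oxalate
Product: 28 C5-deoxygenated tricycle with acetate and epoxy ester
Conditions: Bu3SnH, AIBN, toluene, 110 °C
Reagents that add atoms: none
Why: In this radical deoxygenation of a tertiary methyl oxalate the stannyl radical adds to the oxalate, β-scission releases the tertiary C5 radical (no β-leaving group, no easy ring opening), and hydrogen transfer from Bu3SnH can only occur on the face away from ring C, giving (S)-C5.

Step 19
Reactants: 28 silyl ether
Product: 29 C1 alcohol
Conditions: Bu4NF, AcOH (1:1), THF, 0 °C → rt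
Reagents that add atoms: none
Why: Fluoride desilylation buffered with acetic acid removes the secondary silyl ether without ester cleavage or acyl migration and avoids the epoxide opening that HF-based reagents could cause.

Step 20
Reactants: 29 secondary alcohol
Product: 31 enone acetate, via β,γ-unsaturated ketone 30 (not isolated)
Conditions: Dess–Martin periodinane, pyridine, CH2Cl2, rt; then DBU (0.2 equiv), rt
Reagents that add atoms: none
Why: Dess–Martin oxidation gives the C1 ketone and DBU then moves the exocyclic alkene into conjugation through the C2 dienolate (base-mediated alkene isomerisation); the bridgehead C11–H cannot enolise, so no stereocentre is at risk.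

Step 21
Reactants: 31 enone acetate
Product: 32 C9 alcohol
Conditions: K2CO3 (0.5 equiv), MeOH, 0 °C → rt
Reagents that add atoms: none
Why: Base-catalysed methanolysis removes the acetate much faster than the epoxy ester, whose acyl carbon is shielded by a quaternary α-carbon and a neopentyl carbinol.

Step 22
Reactants: 32 C9 alcohol; 33 angelic acid
Product: 35 target CNP0149458.1, via mixed anhydride 34 (not isolated)
Conditions: 33, 2,4,6-trichlorobenzoyl chloride, Et3N, toluene, rt; then 32, toluene, 80 °C (no DMAP)
Reagents that add atoms: none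
Why: Yamaguchi-type mixed-anhydride esterification run hot without a nucleophilic catalyst is the established way to angeloylate hindered alcohols without Z to E isomerisation, so the Z alkene comes unchanged from angelic acid.

Compound list
1 | (E)-4-acetoxy-2-methylbut-2-enal | CC(=O)OC/C=C(\C)C=O | starting material
2 | 3-methylbutan-2-one | CC(=O)C(C)C | starting material
3 | 2-(diisopinocampheylboryloxy)-3-methylbut-1-ene, Ipc groups of the (+)-α-pinene series | CC(C)C(=C)OB([C@@H]1C[C@@H]2C[C@H]([C@H]1C)C2(C)C)[C@@H]1C[C@@H]2C[C@H]([C@H]1C)C2(C)C | intermediate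
4 | (5R,6E)-8-acetoxy-5-hydroxy-2,6-dimethyloct-6-en-3-one | CC(=O)OC/C=C(\C)[C@H](O)CC(=O)C(C)C | intermediate
5 | (5R,6E)-8-acetoxy-2,6-dimethyl-5-(triethylsilyloxy)oct-6-en-3-one | CC(=O)OC/C=C(\C)[C@H](O[Si](CC)(CC)CC)CC(=O)C(C)C | intermediate
6 | (5R,6E)-8-hydroxy-2,6-dimethyl-5-(triethylsilyloxy)oct-6-en-3-one | OC/C=C(\C)[C@H](O[Si](CC)(CC)CC)CC(=O)C(C)C | intermediate
7 | (2E,4R)-3,7-dimethyl-6-oxo-4-(triethylsilyloxy)oct-2-enal | O=C/C=C(\C)[C@H](O[Si](CC)(CC)CC)CC(=O)C(C)C | intermediate
8 | methyl 3-methylbut-2-enoate | COC(=O)C=C(C)C | starting material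
9 | lithium 1-methoxy-3-methylbuta-1,3-dien-1-olate | [Li+].[O-]C(OC)=CC(C)=C | intermediate
10 | tert-butyl[(1-methoxy-3-methylbuta-1,3-dien-1-yl)oxy]dimethylsilane | C=C(C)C=C(OC)O[Si](C)(C)C(C)(C)C | intermediate
11 | methyl (2E,5S,6E,8R)-5-hydroxy-3,7,11-trimethyl-10-oxo-8-(triethylsilyloxy)dodeca-2,6-dienoate | COC(=O)/C=C(\C)C[C@H](O)/C=C(\C)[C@H](O[Si](CC)(CC)CC)CC(=O)C(C)C | intermediate
12 | methyl (2E,5S,6E,8R)-5-(tert-butyldimethylsilyloxy)-3,7,11-trimethyl-10-oxo-8-(triethylsilyloxy)dodeca-2,6-dienoate | COC(=O)/C=C(\C)C[C@H](O[Si](C)(C)C(C)(C)C)/C=C(\C)[C@H](O[Si](CC)(CC)CC)CC(=O)C(C)C | intermediate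
13 | (2E,5S,6E,8R)-5-(tert-butyldimethylsilyloxy)-3,7,11-trimethyl-10-oxo-8-(triethylsilyloxy)dodeca-2,6-dienoic acid | OC(=O)/C=C(\C)C[C@H](O[Si](C)(C)C(C)(C)C)/C=C(\C)[C@H](O[Si](CC)(CC)CC)CC(=O)C(C)C | intermediate
14 | acid chloride of 13 | ClC(=O)/C=C(\C)C[C@H](O[Si](C)(C)C(C)(C)C)/C=C(\C)[C@H](O[Si](CC)(CC)CC)CC(=O)C(C)C | intermediate
15 | (5S,6E,8R)-5-(tert-butyldimethylsilyloxy)-7,11-dimethyl-3-methylidene-8-(triethylsilyloxy)dodeca-1,6-diene-1,10-dione (vinylketene) | O=C=CC(=C)C[C@H](O[Si](C)(C)C(C)(C)C)/C=C(\C)[C@H](O[Si](CC)(CC)CC)CC(=O)C(C)C | intermediate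
16 | (1R,4S,5R,7R)-4-(tert-butyldimethylsilyloxy)-7-methyl-2-methylidene-7-[(1R)-4-methyl-3-oxo-1-(triethylsilyloxy)pentyl]bicyclo[3.1.1]heptan-6-one | CC(C)C(=O)C[C@@H](O[Si](CC)(CC)CC)[C@@]1(C)[C@H]2C(=O)[C@@H]1C(=C)C[C@@H]2O[Si](C)(C)C(C)(C)C | intermediate
17 | (1R,4S,5R,7R)-4-(tert-butyldimethylsilyloxy)-7-[(1R)-1-hydroxy-4-methyl-3-oxopentyl]-7-methyl-2-methylidenebicyclo[3.1.1]heptan-6-one | CC(C)C(=O)C[C@@H](O)[C@@]1(C)[C@H]2C(=O)[C@@H]1C(=C)C[C@@H]2O[Si](C)(C)C(C)(C)C | intermediate
18 | dilithium alkoxide enolate of 17 (C9 alkoxide, C6=C7 enolate) | [Li+].[Li+].CC(C)=C([O-])C[C@@H]([O-])[C@@]1(C)[C@H]2C(=O)[C@@H]1C(=C)C[C@@H]2O[Si](C)(C)C(C)(C)C | intermediate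
19 | (1S,4R,5R,9R,10R,11R)-1-(tert-butyldimethylsilyloxy)-5,9-dihydroxylongipin-3(15)-en-7-one | O[C@@H]1CC(=O)C(C)(C)[C@]2(O)[C@H]3[C@@H](O[Si](C)(C)C(C)(C)C)CC(=C)[C@@H]2[C@]31C | intermediate
20 | tiglic acid, (E)-2-methylbut-2-enoic acid | C/C=C(\C)C(=O)O | starting material
21 | (E)-2-methylbut-2-en-1-ol | C/C=C(\C)CO | intermediate
22 | [(2R,3R)-2,3-dimethyloxiran-2-yl]methanol | OC[C@@]1(C)O[C@@H]1C | intermediate
23 | (2S,3R)-2,3-dimethyloxirane-2-carboxylic acid (methyl groups cis) | OC(=O)[C@@]1(C)O[C@@H]1C | intermediate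
24 | (1S,4R,5R,7R,9R,10R,11R)-1-(tert-butyldimethylsilyloxy)-5,7-dihydroxylongipin-3(15)-en-9-yl acetate | CC(=O)O[C@@H]1C[C@@H](O)C(C)(C)[C@]2(O)[C@H]3[C@@H](O[Si](C)(C)C(C)(C)C)CC(=C)[C@@H]2[C@]31C | intermediate
25 | (2S,3R)-2,3-dimethyloxirane-2-carboxylic 2,4,6-trichlorobenzoic anhydride | O=C(OC(=O)[C@@]1(C)O[C@@H]1C)c1c(Cl)cc(Cl)cc1Cl | intermediate
26 | (1S,4R,5R,7R,9R,10R,11R)-9-acetoxy-1-(tert-butyldimethylsilyloxy)-5-hydroxylongipin-3(15)-en-7-yl (2S,3R)-2,3-dimethyloxirane-2-carboxylate | CC(=O)O[C@@H]1C[C@@H](OC(=O)[C@@]2(C)O[C@@H]2C)C(C)(C)[C@]2(O)[C@H]3[C@@H](O[Si](C)(C)C(C)(C)C)CC(=C)[C@@H]2[C@]31C | intermediate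
27 | C5 methyl oxalate of 26 (configuration unchanged) | CC(=O)O[C@@H]1C[C@@H](OC(=O)[C@@]2(C)O[C@@H]2C)C(C)(C)[C@]2(OC(=O)C(=O)OC)[C@H]3[C@@H](O[Si](C)(C)C(C)(C)C)CC(=C)[C@@H]2[C@]31C | intermediate
28 | (1S,4R,5S,7R,9R,10R,11R)-9-acetoxy-1-(tert-butyldimethylsilyloxy)longipin-3(15)-en-7-yl (2S,3R)-2,3-dimethyloxirane-2-carboxylate | CC(=O)O[C@@H]1C[C@@H](OC(=O)[C@@]2(C)O[C@@H]2C)C(C)(C)[C@@H]2[C@H]3[C@@H](O[Si](C)(C)C(C)(C)C)CC(=C)[C@@H]2[C@]31C | intermediate
29 | (1S,4R,5S,7R,9R,10R,11R)-9-acetoxy-1-hydroxylongipin-3(15)-en-7-yl (2S,3R)-2,3-dimethyloxirane-2-carboxylate | CC(=O)O[C@@H]1C[C@@H](OC(=O)[C@@]2(C)O[C@@H]2C)C(C)(C)[C@@H]2[C@H]3[C@@H](O)CC(=C)[C@@H]2[C@]31C | intermediate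
30 | (4R,5S,7R,9R,10R,11R)-9-acetoxy-1-oxolongipin-3(15)-en-7-yl (2S,3R)-2,3-dimethyloxirane-2-carboxylate | CC(=O)O[C@@H]1C[C@@H](OC(=O)[C@@]2(C)O[C@@H]2C)C(C)(C)[C@@H]2[C@H]3C(=O)CC(=C)[C@@H]2[C@]31C | intermediate
31 | (4R,5S,7R,9R,10R,11R)-9-acetoxy-1-oxolongipin-2-en-7-yl (2S,3R)-2,3-dimethyloxirane-2-carboxylate | CC(=O)O[C@@H]1C[C@@H](OC(=O)[C@@]2(C)O[C@@H]2C)C(C)(C)[C@@H]2[C@H]3C(=O)C=C(C)[C@@H]2[C@]31C | intermediate
32 | (4R,5S,7R,9R,10R,11R)-9-hydroxy-1-oxolongipin-2-en-7-yl (2S,3R)-2,3-dimethyloxirane-2-carboxylate | O[C@@H]1C[C@@H](OC(=O)[C@@]2(C)O[C@@H]2C)C(C)(C)[C@@H]2[C@H]3C(=O)C=C(C)[C@@H]2[C@]31C | intermediate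
33 | angelic acid, (Z)-2-methylbut-2-enoic acid | C/C=C(/C)C(=O)O | starting material
34 | (Z)-2-methylbut-2-enoic 2,4,6-trichlorobenzoic anhydride | C/C=C(/C)C(=O)OC(=O)c1c(Cl)cc(Cl)cc1Cl | intermediate
35 | (4R,5S,7R,9R,10R,11R)-9-[(Z)-2-methylbut-2-enoyloxy]-1-oxolongipin-2-en-7-yl (2S,3R)-2,3-dimethyloxirane-2-carboxylate, CNP0149458.1 | C/C=C(/C)C(=O)O[C@@H]1C[C@@H](OC(=O)[C@@]2(C)O[C@@H]2C)C(C)(C)[C@@H]2[C@H]3C(=O)C=C(C)[C@@H]2[C@]31C | target

Total step count: 22.
Longest linear sequence: 18 steps (steps 1–4, 6–11 and 15–22); step 5 and steps 12–14 are side branches.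

Steps most likely to fail

Step 9. The alkene carries two allylic silyloxy groups and may react too slowly, so that ketene oligomerisation or amine-induced loss of the β-silyloxy group in the side chain takes over. The fallback replaces the ketene by the more electrophilic keteniminium ion. It sets out from acid 13: acid chloride 14 is made as before and quenched with pyrrolidine to give the pyrrolidine amide F1. Tf2O and 2,4,6-collidine in hot 1,2-dichloroethane should convert it, through the vinylketeniminium ion and the same two bond formations (C5–C11, C4–C10), into the cyclobutaniminium triflate F2. Hydrolysis with aqueous NaHCO3 returns to the route at cyclobutanone 16.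

Step 11. The lithium aldolate of the congested tertiary cyclobutanol may revert by retro-aldol cleavage, or the neighbouring silyl group may migrate to the new alkoxide before the quench. The fallback is a Mukaiyama aldol, in which silyl transfer makes the ring closure irreversible under non-basic conditions. It sets out from 17: dianion 18 is generated as before but trapped at −78 °C with Me3SiCl to give the bis(trimethylsilyl) enol ether F3. Catalytic Me3SiOTf in CH2Cl2 at −78 °C should close ring C to the bis(trimethylsilyl) ether F4, and citric acid in MeOH removes both trimethylsilyl groups, returning to the route at 19. Any enol ether formed on the methylene side cannot cyclise and is hydrolysed back to 17 for recycling.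

Step 17. The tertiary cyclobutanol sits between the quaternary C6 and the C1 silyl ether and may resist intermolecular acylation, or its oxalate may fragment poorly in step 18. The fallback makes the acylation intramolecular and uses a Barton–McCombie-type cleavage. It sets out from 26: Bu4NF/AcOH removes the C1 silyl group to give the 1,5-diol F5. Its two hydroxyls are syn and 1,3-related, so 1,1'-thiocarbonyldiimidazole (DMAP, toluene, 80 °C) should close the six-membered cyclic thionocarbonate F6. Bu3SnH/AIBN in hot toluene should cleave the C5–O bond on the side of the tertiary radical, and aqueous KF work-up frees the C1 hydroxyl. The sequence returns to the route at alcohol 29, bypassing 27 and 28.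

Further compounds
F1 | step 9 | pyrrolidine amide of acid 13 | O=C(N1CCCC1)/C=C(\C)C[C@H](O[Si](C)(C)C(C)(C)C)/C=C(\C)[C@H](O[Si](CC)(CC)CC)CC(=O)C(C)C
F2 | step 9 | cyclobutaniminium triflate (pyrrolidinium ylidene at C5 of the skeleton of 16) | CC(C)C(=O)C[C@@H](O[Si](CC)(CC)CC)[C@@]1(C)[C@H]2C(=[N+]3CCCC3)[C@@H]1C(=C)C[C@@H]2O[Si](C)(C)C(C)(C)C.[O-]S(=O)(=O)C(F)(F)F
F3 | step 11 | bis(trimethylsilyl) enol ether of 17 (C9 silyl ether, C6=C7 silyl enol ether) | CC(C)=C(O[Si](C)(C)C)C[C@@H](O[Si](C)(C)C)[C@@]1(C)[C@H]2C(=O)[C@@H]1C(=C)C[C@@H]2O[Si](C)(C)C(C)(C)C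
F4 | step 11 | 5,9-bis(trimethylsilyl) ether of 19 | C[Si](C)(C)O[C@@H]1CC(=O)C(C)(C)[C@]2(O[Si](C)(C)C)[C@H]3[C@@H](O[Si](C)(C)C(C)(C)C)CC(=C)[C@@H]2[C@]31C
F5 | step 17 | 1,5-diol (26 without the C1 silyl group) | CC(=O)O[C@@H]1C[C@@H](OC(=O)[C@@]2(C)O[C@@H]2C)C(C)(C)[C@]2(O)[C@H]3[C@@H](O)CC(=C)[C@@H]2[C@]31C
F6 | step 17 | 1,5-cyclic thionocarbonate of F5 | CC(=O)O[C@@H]1C[C@@H](OC(=O)[C@@]2(C)O[C@@H]2C)C(C)(C)[C@]2(OC4=S)[C@H]3[C@@H](O4)CC(=C)[C@@H]2[C@]31C
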